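The runs were computed on assumed constants; the scatter is artificial.

Per day, a share of the starting material becomes intermediate and a share of the intermediate leaves, so two constants in that unit carry this comparison.

| flask | starting material | reagent | remark | time |
|---|---|---|---|---|
| elm | 0.10 M | 0.25 M | run made earlier |  |
| alder | 0.15 M | 0.25 M | run made earlier |  |
| zeta | 0.10 M | 0.250 M | everything together in a closed stirred flask, run for 4.0 d | 4.0 d |
| beta | 0.10 M (fed, over 3.20 d) | 0.250 M | all but starting material at the start; starting material goes in evenly over 3.20 d, the run ends at 4.0 d | 4.0 d |
| gamma | 0.10 M | 0.250 M | one stirred flow tank at steady state, fed with the mixture as stated, mean residence time 4.0 d |  |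
| alpha | 0.10 M | 0.250 M (fed, over 3.20 d) | a stirred flask in which reagent is dosed at a steady rate over 3.20 d without added volume, worked up at 4.0 d | 4.0 d |

- elm (time / d: intermediate / %, target / %, starting material / %): 0.208: 6.4, 0.1, 93.8; 0.417: 12.1, 0.2, 87.4; 1.04: 24.7, 2.0, 72.4; 2.50: 39.1, 8.6, 49.4
- alder (time / h: intermediate / %, target / %, starting material / %): 2.50: 3.6, 0, 95.6; 5.00: 6.2, 0, 93.8; 12.0: 13.6, 0, 85.9; 30.0: 26.9, 2.7, 69.1

(standard deviation of a reading: 0.5 percentage points)

- the stated concentrations are those of everything mixed, before any reaction; amounts are the same in each set-up
- the numbers in the tables scatter by 0.5 percentage points (one standard deviation)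
- the feed brings no volume worth counting
- the earlier runs were made in a closed, stirred flask

1. the set-up with the highest amount of intermediate at the outlet or at the end, in percent of the starting material put in ("none" if the first two lie within 2 percentage points) (zeta / beta / gamma / alpha / none)
2. amount of intermediate at the outlet or at the end, in percent of the starting material put in, zeta
3. amount of intermediate at the outlet or at the end, in percent of the starting material put in, beta
4. amount of intermediate at the outlet or at the end, in percent of the starting material put in, gamma
5. amount of intermediate at the outlet or at the end, in percent of the starting material put in, alpha

In the elm run, starting material falls to 49.4% at 2.50 d, a mean constant of 0.282 /d. Over that span the midpoint c(reagent) is 0.225 M, taking one reagent per starting material. Both runs share one reagent level, so a first step proportional to c(reagent) is an assumption.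

Between the last two elm readings, the charge that is neither starting material nor intermediate grows, and dividing that growth by the span and the mean intermediate gives an exit constant of 0.185 /d.

Zeta has two extreme versions. With reagent held at its charge, the pseudo-first-order constant is 0.314 /d, and the two-step formula gives 46.8% intermediate. With reagent held at 0.150 M, its level once the whole charge has taken one reagent each, the constant is 0.188 /d and the formula gives 35.7%. Reagent moves from the first level toward the second, so the reckoning places zeta between them.

Its midpoint c(reagent) is 0.216 M, which gives the mean-reagent constant, the first-order constant with the reagent curve replaced by its mean: 0.271 /d. Zeta then comes to 43.8%. Reagent use is 0.0431 M in the first half of the run against 0.0245 M in the second, so the midpoint, and this figure, lean high.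

The forecast gives 46% for zeta, 37.5% for beta, 32.5% for gamma and 39% for alpha, and names zeta: “Batch wins: reagent is present longest and there is no back-mixing”. The reckoning here stands lower for zeta.

The flasks give 41.8% in zeta, 35.9% in beta, 28.1% in gamma and 36.5% in alpha, so zeta stands highest, and the forecast held within its tolerance.

    reagent + target → over-reaction product (k = 0.0520 /M/h)
    target ⇌ isomer of the product (K = 12.0, k = 0.00990 /h)
    starting material + reagent → intermediate (k = 0.0540 /M/h)
    intermediate → target (k = 0.00810 /h)

In zeta, starting material by its own step has a half-life of 2.1 d at charged reagent, shorter than the 3.6 d of intermediate by its step, and the flask ends 2 percentage points below the mean-reagent reckoning. In gamma, zeta's mean-reagent constant and the exit constant over the mean residence time give 29.9% for a stirred tank, and gamma stands at 28.1%.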